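**Strategy**

Ring C (C8, C9, C11, C12, C13, C14; locants below) is a cyclohexane that shares the C8–C9 bond with ring B and carries the quaternary centres C9 and C14. It is read as an intramolecular Diels–Alder adduct: diene C9=C11–C12=C13, dienophile C8=C14, tether C10–C5–C6–C7. One cycloaddition of an acyclic (E)-enal/vinylallene trienal closes rings B and C and sets the trans-fused C8/C9 pair under control of a syn C5/C10 aldol stereodiad. The allene leaves C13 without an inside substituent, so the C9 methyl can sit inside; its exocyclic methylene later becomes the C13 methyl. C14 is then benzylated, its formyl group becomes the methyl, and the C5 ketone becomes the isopropylidene.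

Key step: step 9

Locants used throughout (seco-diterpenoid numbering): C1–C3 = propanoic acid chain on C10 (C3 = CO2H); C4 = isopropylidene carbon on C5; ring B = C5, C6, C7, C8, C9, C10; ring C = C8, C9, C11, C12, C13, C14; C14 bears the benzylic CH2; β = the face of the C9 methyl group, α = the opposite face.

Assumption: compounds 1, 2, 4, 10, 12, 16 and 24 are bought; the configuration at C5 in 25 is immaterial because C5 becomes sp2 in the same step.

**Route**

Step 1
Reactants: 1 (R)-4-benzyl-1,3-thiazolidine-2-thione; 2 5-(tert-butoxy)-5-oxopentanoic acid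
Product: 3 tert-butyl 5-[(4R)-4-benzyl-2-thioxo-1,3-thiazolidin-3-yl]-5-oxopentanoate
Conditions: DCC, DMAP (cat.), CH2Cl2, 0 °C → rt
Reagents that add atoms: none
Why: Carbodiimide N-acylation of the auxiliary with the glutaric half-ester; no stereocenter is formed.

Step 2
Reactants: 3 N-acyl thiazolidinethione; 4 pent-4-enal
Product: 5 tert-butyl (4R,5S)-4-{[(4R)-4-benzyl-2-thioxo-1,3-thiazolidin-3-yl]carbonyl}-5-hydroxynon-8-enoate
Conditions: TiCl4, i-Pr2NEt, N-methyl-2-pyrrolidinone, CH2Cl2, 0 °C; then 4, 0 °C
Reagents that add atoms: none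
Why: Titanium enolate aldol of an N-acyl thiazolidinethione (Crimmins aldol, Evans-syn mode), in which the Z-enolate reacts through the non-chelated chair and the (R)-auxiliary sets C10 (R) and C5 (S) in a syn relation.

Step 3
Reactants: 5 syn aldol
Product: 6 tert-butyl (4R,5S)-4-{[(4R)-4-benzyl-2-thioxo-1,3-thiazolidin-3-yl]carbonyl}-5-{[tert-butyl(dimethyl)silyl]oxy}non-8-enoate
Conditions: TBSOTf, 2,6-lutidine, CH2Cl2, 0 °C
Reagents that add atoms: tert-butyldimethylsilyl trifluoromethanesulfonate CC(C)(C)[Si](C)(C)OS(=O)(=O)C(F)(F)F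
Why: Silyl triflate silylation of the secondary alcohol, which blocks retro-aldol and later keeps the C5 oxygen equatorial in the cycloaddition; no stereocenter changes.

Step 4
Reactants: 6 silyl ether
Product: 7 tert-butyl (4R,5S)-5-{[tert-butyl(dimethyl)silyl]oxy}-4-formylnon-8-enoate
Conditions: i-Bu2AlH, CH2Cl2, −78 °C
Reagents that add atoms: none
Why: Partial hydride reduction of the activated thioimide gives the aldehyde and releases the auxiliary, while the tert-butyl ester should survive at −78 °C and C10 is not epimerised.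

Step 5
Reactants: 7 aldehyde
Product: 8 tert-butyl (4S,5S)-5-{[tert-butyl(dimethyl)silyl]oxy}-4-ethynylnon-8-enoate
Conditions: dimethyl (1-diazo-2-oxopropyl)phosphonate, K2CO3, MeOH, 0 °C → rt
Reagents that add atoms: dimethyl (1-diazo-2-oxopropyl)phosphonate COP(=O)(OC)C(=[N+]=[N-])C(C)=O
Why: Ohira–Bestmann (Seyferth–Gilbert) homologation converts the aldehyde into the terminal alkyne (C9≡C11) under carbonate conditions that should leave the α-stereocenter untouched.

Step 6
Reactants: 8 alkyne
Product: 9 tert-butyl (4S,5S)-5-{[tert-butyl(dimethyl)silyl]oxy}-4-[(1E)-1-(4,4,5,5-tetramethyl-1,3,2-dioxaborolan-2-yl)prop-1-en-2-yl]non-8-enoate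
Conditions: B2pin2, MeI, CuCl (10 mol%), Xantphos (10 mol%), NaOt-Bu, THF, rt
Reagents that add atoms: bis(pinacolato)diboron CC1(C)OB(OC1(C)C)B1OC(C)(C)C(C)(C)O1; iodomethane CI
Why: Copper-catalysed syn carboboration (methylboration) puts boron on the terminal carbon and traps the alkenylcopper with MeI with retention, which fixes the C9=C11 geometry (C10 trans to boron); it is run before the enal is installed so that no conjugate borylation can occur.

Step 7
Reactants: 9 alkenylboronate; 10 (E)-but-2-enal
Product: 11 tert-butyl (4S,5S,8E)-5-{[tert-butyl(dimethyl)silyl]oxy}-10-oxo-4-[(1E)-1-(4,4,5,5-tetramethyl-1,3,2-dioxaborolan-2-yl)prop-1-en-2-yl]dec-8-enoate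
Conditions: second-generation Hoveyda–Grubbs catalyst (5 mol%), excess 10, CH2Cl2, 40 °C
Reagents that add atoms: none
Why: Olefin cross-metathesis of the terminal alkene with excess crotonaldehyde should give the (E)-enal under thermodynamic control, the trisubstituted alkenylboronate being inert.

Step 8
Reactants: 11 enal boronate; 12 methyl prop-2-yn-1-yl carbonate
Product: 13 tert-butyl (4S,5S,8E)-5-{[tert-butyl(dimethyl)silyl]oxy}-4-[(2E)-hexa-2,4,5-trien-2-yl]-10-oxodec-8-enoate
Conditions: Pd(PPh3)4 (5 mol%), THF, 40 °C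
Reagents that add atoms: none
Why: Cross-coupling of the alkenylboronate with a propargylic carbonate through an allenylpalladium intermediate (the methoxide released from the carbonate activates boron) gives the vinylallene with retention of the C9=C11 geometry, at a temperature where the [1,5]-hydrogen shift is slow.

Step 9
Reactants: 13 vinylallene trienal
Product: 14 Diels–Alder adduct, trans-fused rings B/C: 5α-OSi(t-Bu)Me2, 10β-CH2CH2CO2t-Bu (10α-H), 9β-CH3, 8α-H, C11=C12, 13-methylidene, 14α-CHO (14β-H)
Conditions: Me2AlCl (1.2 equiv), CH2Cl2, −78 → −30 °C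
Reagents that add atoms: none
Why: Me2AlCl binds the formyl oxygen and the (E)-enal adds across the s-cis vinylallene (C9=C11–C12=C13, the inner π bond of the allene) in a concerted, asynchronous [4+2] cycloaddition. The closest known reactions are the Lewis acid-promoted type 1 intramolecular Diels–Alder reaction of (E)-deca-2,7,9-trienals and the Diels–Alder reaction of vinylallenes. Ring C is closed by the two new σ bonds C8–C9 and C13–C14 (suprafacial on both partners), and ring B is closed at the same time as the fused six-membered tether ring C5–C6–C7–C8–C9–C10 in a chair-like arrangement. C8 and C9 follow from the endo position of the complexed formyl group with the tether exo and from the C9=C11 geometry (C10 outside, CH3 inside), which gives the trans ring fusion with the angular methyl; the diene face is chosen by the C5 silyloxy group and the C10 side chain, which are both equatorial in only one chair; C14 is formed as an epimerisable α-CHO centre and is fixed in step 13. The step needs endo over exo and one diene face: the Lewis acid and the (E)-enal secure the first, the syn C5/C10 stereodiad secures the second, and the sp-hybridised C13 has no inside substituent, so the inside C9 methyl does not destabilise the s-cis conformer. The low temperature keeps the [1,5]-hydrogen shift of the cis-methyl vinylallene from competing.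

Step 10
Reactants: 14 Diels–Alder adduct
Product: 15 saturated aldehyde: as 14, but C11–C12 saturated and 13β-CH3 (13α-H)
Conditions: H2 (1 atm), Pd/C, EtOAc, rt (14 used at once)
Reagents that add atoms: none
Why: Heterogeneous hydrogenation of the conjugated diene should occur from the α face, opposite the angular C9 methyl, so hydrogen is delivered to C13 on the α face and the new C13 methyl is β (equatorial).

Step 11
Reactants: 16 2,6-dimethylbenzene-1,4-diol
Product: 17 2,5-dimethoxy-1,3-dimethylbenzene
Conditions: MeI, K2CO3, acetone, reflux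
Reagents that add atoms: iodomethane CI
Why: Williamson O-methylation of both phenols.

Step 12
Reactants: 17 dimethyl ether
Product: 18 1-(bromomethyl)-2,5-dimethoxy-3-methylbenzene
Conditions: NBS (0.9 equiv), AIBN (cat.), PhCF3, 80 °C
Reagents that add atoms: N-bromosuccinimide BrN1C(=O)CCC1=O
Why: Wohl–Ziegler benzylic bromination, in which the two methyl groups of 17 are equivalent, so monobromination gives one constitutional isomer and substoichiometric NBS limits the dibromide.

Step 13
Reactants: 15 saturated aldehyde; 18 benzylic bromide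
Product: 19 quaternary aldehyde: 14α-(2,5-dimethoxy-3-methylbenzyl), 14β-CHO, otherwise as 15
Conditions: KOt-Bu, THF, −78 °C; then 18, −78 → 0 °C
Reagents that add atoms: none
Why: C-alkylation of the potassium enolate of the α-branched aldehyde with the reactive benzylic bromide, in which the electrophile enters on the α face (equatorial attack) because the β face of C14 is blocked by the syn-axial C9 methyl, placing CH2Ar α and CHO β.

Step 14
Reactants: 19 quaternary aldehyde
Product: 21 14β-methyl compound (5α-silyl ether, aryl dimethyl ether, tert-butyl ester), via tosylhydrazone 20 (not isolated)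
Conditions: TsNHNH2, EtOH, 60 °C; then catecholborane, CHCl3, 0 °C; then NaOAc·3H2O, 60 °C
Reagents that add atoms: none
Why: Catecholborane reduction of the tosylhydrazone (Kabalka deoxygenation), in which acetate triggers loss of sulfinate and N2 from the diazene, turns the neopentyl CHO into the C14 methyl without touching the quaternary centre.

Step 15
Reactants: 21 14β-methyl silyl ether
Product: 22 5α-alcohol
Conditions: HF·pyridine, THF, 0 °C → rt
Reagents that add atoms: none
Why: Fluoride cleavage of the silyl ether under mildly acidic conditions, which avoids alkoxide-driven lactonisation onto the tert-butyl ester.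

Step 16
Reactants: 22 5α-alcohol
Product: 23 C5 ketone
Conditions: Dess–Martin periodinane, NaHCO3, CH2Cl2, rt
Reagents that add atoms: none
Why: Dess–Martin oxidation to the ring B ketone, in which C10 should keep its configuration because the equatorial side chain is also the thermodynamic arrangement.

Step 17
Reactants: 23 C5 ketone; 24 phenyl 2-methylpropanoate
Product: 26 5-isopropylidene compound (aryl dimethyl ether, tert-butyl ester), via spiro β-lactone 25 (not isolated)
Conditions: LiN(i-Pr)2, THF, −78 °C; then 23, −78 → 0 °C; work-up; toluene, 110 °C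
Reagents that add atoms: none
Why: Phenyl ester enolate aldol–lactonisation (β-lactone synthesis, the aldolate expels phenoxide) followed by thermal [2+2] cycloreversion with loss of CO2 places the tetrasubstituted C4=C5 double bond regiospecifically and without acid or strong base acting on C10; the enolate should add on the equatorial (α) side and the C5 configuration is then lost.

Step 18
Reactants: 26 isopropylidene compound
Product: 28 hydroquinone tert-butyl ester, via quinone 27 (not isolated)
Conditions: (NH4)2Ce(NO3)6, MeCN/H2O, 0 °C; then Na2S2O4, EtOAc/H2O, rt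
Reagents that add atoms: none
Why: Oxidative demethylation of the hydroquinone dimethyl ether to the quinone and dithionite reduction to the hydroquinone, with the tetrasubstituted alkene and the ester expected to survive brief exposure at 0 °C.

Step 19
Reactants: 28 hydroquinone
Product: 29 monoacetate tert-butyl ester (acetate on the unhindered oxygen)
Conditions: Ac2O (1.05 equiv), pyridine, CH2Cl2, 0 °C
Reagents that add atoms: acetic anhydride CC(=O)OC(C)=O
Why: Site-selective O-acetylation, because the hydroxyl flanked by the ring methyl and the neopentyl CH2 is shielded and one equivalent of anhydride should acylate the unhindered hydroxyl.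

Step 20
Reactants: 29 monoacetate tert-butyl ester
Product: 30 CNP0144688.2 (target)
Conditions: TMSOTf, 2,6-lutidine, CH2Cl2, 0 °C → rt; then H2O
Reagents that add atoms: none
Why: Silyl triflate-mediated cleavage of the tert-butyl ester (loss of isobutene through the silyl ester) under lutidine buffering should spare the aryl acetate and the acid-sensitive isopropylidene, and aqueous work-up hydrolyses the silyl ester and the aryl silyl ether.

**Compound list**

1 | (R)-4-benzyl-1,3-thiazolidine-2-thione | S=C1SC[C@@H](Cc2ccccc2)N1 | starting material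
2 | 5-(tert-butoxy)-5-oxopentanoic acid | OC(=O)CCCC(=O)OC(C)(C)C | starting material
3 | tert-butyl 5-[(4R)-4-benzyl-2-thioxo-1,3-thiazolidin-3-yl]-5-oxopentanoate | S=C1SC[C@@H](Cc2ccccc2)N1C(=O)CCCC(=O)OC(C)(C)C | intermediate
4 | pent-4-enal | C=CCCC=O | starting material
5 | tert-butyl (4R,5S)-4-{[(4R)-4-benzyl-2-thioxo-1,3-thiazolidin-3-yl]carbonyl}-5-hydroxynon-8-enoate | S=C1SC[C@@H](Cc2ccccc2)N1C(=O)[C@H](CCC(=O)OC(C)(C)C)[C@@H](O)CCC=C | intermediate
6 | tert-butyl (4R,5S)-4-{[(4R)-4-benzyl-2-thioxo-1,3-thiazolidin-3-yl]carbonyl}-5-{[tert-butyl(dimethyl)silyl]oxy}non-8-enoate | S=C1SC[C@@H](Cc2ccccc2)N1C(=O)[C@H](CCC(=O)OC(C)(C)C)[C@@H](O[Si](C)(C)C(C)(C)C)CCC=C | intermediate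
7 | tert-butyl (4R,5S)-5-{[tert-butyl(dimethyl)silyl]oxy}-4-formylnon-8-enoate | O=C[C@H](CCC(=O)OC(C)(C)C)[C@@H](O[Si](C)(C)C(C)(C)C)CCC=C | intermediate
8 | tert-butyl (4S,5S)-5-{[tert-butyl(dimethyl)silyl]oxy}-4-ethynylnon-8-enoate | C#C[C@H](CCC(=O)OC(C)(C)C)[C@@H](O[Si](C)(C)C(C)(C)C)CCC=C | intermediate
9 | tert-butyl (4S,5S)-5-{[tert-butyl(dimethyl)silyl]oxy}-4-[(1E)-1-(4,4,5,5-tetramethyl-1,3,2-dioxaborolan-2-yl)prop-1-en-2-yl]non-8-enoate | CC1(C)OB(/C=C(C)/[C@H](CCC(=O)OC(C)(C)C)[C@@H](O[Si](C)(C)C(C)(C)C)CCC=C)OC1(C)C | intermediate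
10 | (E)-but-2-enal | C/C=C/C=O | starting material
11 | tert-butyl (4S,5S,8E)-5-{[tert-butyl(dimethyl)silyl]oxy}-10-oxo-4-[(1E)-1-(4,4,5,5-tetramethyl-1,3,2-dioxaborolan-2-yl)prop-1-en-2-yl]dec-8-enoate | CC1(C)OB(/C=C(C)/[C@H](CCC(=O)OC(C)(C)C)[C@@H](O[Si](C)(C)C(C)(C)C)CC/C=C/C=O)OC1(C)C | intermediate
12 | methyl prop-2-yn-1-yl carbonate | COC(=O)OCC#C | starting material
13 | tert-butyl (4S,5S,8E)-5-{[tert-butyl(dimethyl)silyl]oxy}-4-[(2E)-hexa-2,4,5-trien-2-yl]-10-oxodec-8-enoate | O=C/C=C/CC[C@H](O[Si](C)(C)C(C)(C)C)[C@@H](CCC(=O)OC(C)(C)C)/C(C)=C/C=C=C | intermediate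
14 | Diels–Alder adduct: trans-fused rings B/C, 5α-OSi(t-Bu)Me2, 10β-CH2CH2CO2t-Bu, 9β-CH3, 8α-H, C11=C12, 13-methylidene, 14α-CHO | O=C[C@@H]2[C@H]3CC[C@H](O[Si](C)(C)C(C)(C)C)[C@@H](CCC(=O)OC(C)(C)C)[C@]3(C)C=CC2=C | intermediate
15 | saturated aldehyde: as 14 with C11–C12 saturated and 13β-CH3 | O=C[C@@H]2[C@H]3CC[C@H](O[Si](C)(C)C(C)(C)C)[C@@H](CCC(=O)OC(C)(C)C)[C@]3(C)CC[C@H]2C | intermediate
16 | 2,6-dimethylbenzene-1,4-diol | Cc1cc(O)cc(C)c1O | starting material
17 | 2,5-dimethoxy-1,3-dimethylbenzene | COc1cc(C)c(OC)c(C)c1 | intermediate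
18 | 1-(bromomethyl)-2,5-dimethoxy-3-methylbenzene | COc1cc(C)c(OC)c(CBr)c1 | intermediate
19 | quaternary aldehyde: 14α-(2,5-dimethoxy-3-methylbenzyl), 14β-CHO, 13β-CH3, 5α-silyl ether | COc1cc(C)c(OC)c(C[C@]2(C=O)[C@H]3CC[C@H](O[Si](C)(C)C(C)(C)C)[C@@H](CCC(=O)OC(C)(C)C)[C@]3(C)CC[C@H]2C)c1 | intermediate
20 | tosylhydrazone of 19 | COc1cc(C)c(OC)c(C[C@]2(C=NNS(=O)(=O)c4ccc(C)cc4)[C@H]3CC[C@H](O[Si](C)(C)C(C)(C)C)[C@@H](CCC(=O)OC(C)(C)C)[C@]3(C)CC[C@H]2C)c1 | intermediate
21 | 14β-methyl compound: 14α-(2,5-dimethoxy-3-methylbenzyl), 5α-silyl ether, tert-butyl ester | COc1cc(C)c(OC)c(C[C@]2(C)[C@H]3CC[C@H](O[Si](C)(C)C(C)(C)C)[C@@H](CCC(=O)OC(C)(C)C)[C@]3(C)CC[C@H]2C)c1 | intermediate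
22 | 5α-alcohol | COc1cc(C)c(OC)c(C[C@]2(C)[C@H]3CC[C@H](O)[C@@H](CCC(=O)OC(C)(C)C)[C@]3(C)CC[C@H]2C)c1 | intermediate
23 | C5 ketone | COc1cc(C)c(OC)c(C[C@]2(C)[C@H]3CCC(=O)[C@@H](CCC(=O)OC(C)(C)C)[C@]3(C)CC[C@H]2C)c1 | intermediate
24 | phenyl 2-methylpropanoate | CC(C)C(=O)Oc1ccccc1 | starting material
25 | spiro β-lactone at C5 (3,3-dimethyloxetan-2-one, lactone oxygen on the β face) | COc1cc(C)c(OC)c(C[C@]2(C)[C@H]3CC[C@@]4(OC(=O)C4(C)C)[C@@H](CCC(=O)OC(C)(C)C)[C@]3(C)CC[C@H]2C)c1 | intermediate
26 | 5-isopropylidene compound, aryl dimethyl ether, tert-butyl ester | COc1cc(C)c(OC)c(C[C@]2(C)[C@H]3CCC(=C(C)C)[C@@H](CCC(=O)OC(C)(C)C)[C@]3(C)CC[C@H]2C)c1 | intermediate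
27 | 2-methyl-6-alkyl-1,4-benzoquinone tert-butyl ester | CC1=CC(=O)C=C(C[C@]2(C)[C@H]3CCC(=C(C)C)[C@@H](CCC(=O)OC(C)(C)C)[C@]3(C)CC[C@H]2C)C1=O | intermediate
28 | hydroquinone tert-butyl ester | Cc1cc(O)cc(C[C@]2(C)[C@H]3CCC(=C(C)C)[C@@H](CCC(=O)OC(C)(C)C)[C@]3(C)CC[C@H]2C)c1O | intermediate
29 | monoacetate tert-butyl ester (Ar = 5-acetoxy-2-hydroxy-3-methylphenyl) | CC(=O)Oc1cc(C)c(O)c(C[C@]2(C)[C@H]3CCC(=C(C)C)[C@@H](CCC(=O)OC(C)(C)C)[C@]3(C)CC[C@H]2C)c1 | intermediate
30 | CNP0144688.2: 5-isopropylidene, 10β-CH2CH2CO2H (10α-H), 9β-CH3, 8α-H, 13β-CH3, 14β-CH3, 14α-CH2Ar (Ar = 5-acetoxy-2-hydroxy-3-methylphenyl) | CC(=O)Oc1cc(C)c(O)c(C[C@]2(C)[C@H]3CCC(=C(C)C)[C@@H](CCC(=O)O)[C@]3(C)CC[C@H]2C)c1 | target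

**Step count and risks**

Total step count: 20. Longest linear sequence: 18 steps (steps 1–10 and 13–20, from 1 to 30); steps 11 and 12 are a two-step side branch to 18.

The three steps most likely to fail:

Step 9 (cycloaddition). The endo (trans-fusion) preference may erode, or the cis-methyl vinylallene may be consumed by [1,5]-hydrogen shift or Lewis acid-induced oligomerisation before it cyclises. The fallback sets out from 11 and replaces the allene by a plain diene. Suzuki–Miyaura coupling of 11 with (E)-1-bromoprop-1-ene (Pd(PPh3)4, K3PO4, THF/H2O, 40 °C) should give the (2E,4E)-diene trienal F1. The same Me2AlCl-promoted intramolecular Diels–Alder reaction should then give the trans-fused 13α-methyl adduct F2, because the outside methyl ends cis to C10. Dehydrogenation with IBX (DMSO, 70 °C), directed to the doubly activated allylic C13–H, should give the conjugated dienal F3, in which C13 is planar. Hydrogenation (H2, Pd/C) from the α face comes back to the route at 15; its C14 epimer serves equally, since step 13 passes through the C14 enolate.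

Step 10 (hydrogenation). Facial selectivity at C13 may be poor, or the reduction may stall at a hindered C12=C13 alkene after 1,4-addition. The fallback sets out from 14 and inverts the order of events. Alkylation of the extended enolate of 14 at its α-carbon (KOt-Bu, then 18, THF, −78 → 0 °C) should give the benzylated diene aldehyde F4. Its β face then carries both the C9 methyl and the axial C14 formyl group, so hydrogenation (H2, Pd/C) is steered more strongly to the α face and comes back to the route at 19.

Step 17 (isopropylidene). The hindered ketone may be enolised by the ester enolate instead of attacked, and the cycloreversion has to build allylic 1,3-strain against the equatorial C10 chain. The fallback sets out from 23 and comes back at 26 in one operation by a McMurry mixed reductive coupling with excess acetone (low-valent titanium from TiCl4 and Zn, pyridine, THF, reflux). This deoxygenative route needs no carbanion addition and makes no new compound (F0).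

Further compounds
F1 | step 9 | tert-butyl (4S,5S,8E)-5-{[tert-butyl(dimethyl)silyl]oxy}-4-[(2E,4E)-hexa-2,4-dien-2-yl]-10-oxodec-8-enoate | O=C/C=C/CC[C@H](O[Si](C)(C)C(C)(C)C)[C@@H](CCC(=O)OC(C)(C)C)/C(C)=C/C=C/C
F2 | step 9 | 13α-methyl Diels–Alder adduct: trans-fused rings B/C, C11=C12, 14α-CHO, otherwise as 14 | O=C[C@@H]2[C@H]3CC[C@H](O[Si](C)(C)C(C)(C)C)[C@@H](CCC(=O)OC(C)(C)C)[C@]3(C)C=C[C@@H]2C
F3 | step 9 | conjugated dienal: C11=C12 and C13=C14, 13-CH3, 14-CHO, otherwise as 14 | O=CC=2[C@H]3CC[C@H](O[Si](C)(C)C(C)(C)C)[C@@H](CCC(=O)OC(C)(C)C)[C@]3(C)C=CC=2C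
F4 | step 10 | benzylated diene aldehyde: 14α-(2,5-dimethoxy-3-methylbenzyl), 14β-CHO, C11=C12, 13-methylidene | COc1cc(C)c(OC)c(C[C@]2(C=O)[C@H]3CC[C@H](O[Si](C)(C)C(C)(C)C)[C@@H](CCC(=O)OC(C)(C)C)[C@]3(C)C=CC2=C)c1
F0 | step 17 | none | none
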